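**Plan**

- Retrosynthetic cuts, in order: the configuration of the lactol carbon (fixed last); the two methyl ethers that mask the lactol OH and the CH2OH; the aryl ester C(=O)–O bond of the seven-membered ring; the two ring A C–C bonds on either side of the ester-bearing/methyl-bearing carbon pair; and the vinyl C–O bond that ties ring B to a cyclohexenone.
- Enabling feature: ring A has its ester carbon and methyl on adjacent carbons, and its ether oxygen and phenol oxygen meta to each other with the formyl carbon between them. A 1-aryloxy-2-allyl-3-silyloxycyclohexa-1,3-diene and a but-2-ynoate give exactly this pattern once the saturated C5–C6 bridge leaves as ethylene.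
- Forward order: ring B (bought as methyl 2,4-dihydroxy-3-methylbenzoate) is substituted at every carbon, O-linked to 2-allyl-3-chlorocyclohexenone and enol-silylated. The Alder–Rickert step then builds ring A. Both allyl groups are cut down to formyl groups, the five-membered pseudo-ester ring is closed, and debenzylation and lactonization close the seven-membered ring.
- Stereochemistry: the only stereocentre is the lactol carbon. It is carried as a racemate and fixed as (S) in the last step by seeded crystallization with epimerization in solution.

Key step: step 14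

Assumption: the lactol carbon epimerizes in solution through the ring-opened formyl acid, so the (S)-configuration can only be fixed in the solid; it is assumed that the racemate crystallizes as a conglomerate and that (S)-seed crystals are at hand from a few milligrams of racemate separated once on a chiral stationary phase.

**Route**

Step 1
Reactants: 1 methyl 2,4-dihydroxy-3-methylbenzoate
Product: 2 methyl 2,4-diacetoxy-3-methylbenzoate
Conditions: Ac2O, pyridine, DMAP (cat.), rt
Reagents that add atoms: acetic anhydride, CC(=O)OC(C)=O
Why: Acylation of both phenols (DMAP catalysis overcomes the hydrogen bond of the 2-OH) makes the ring electron-poor, so that the following radical bromination should not be accompanied by ring bromination.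

Step 2
Reactants: 2 methyl 2,4-diacetoxy-3-methylbenzoate
Product: 3 methyl 2,4-diacetoxy-3-(bromomethyl)benzoate
Conditions: NBS (1.05 equiv), AIBN (cat.), PhCF3, 85 °C
Reagents that add atoms: N-bromosuccinimide, O=C1CCC(=O)N1Br
Why: Wohl–Ziegler benzylic bromination should take place at the only methyl group, as it does with 2,6-diacetoxytoluene, and one equivalent of NBS limits dibromination.

Step 3
Reactants: 3 methyl 2,4-diacetoxy-3-(bromomethyl)benzoate
Product: 4 methyl 2,4-dihydroxy-3-(methoxymethyl)benzoate
Conditions: K2CO3, MeOH (dilute), 0 °C → rt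
Reagents that add atoms: methanol, CO
Why: Carbonate-mediated methanolysis of the two aryl acetates and phenoxide-assisted solvolysis of the ortho-hydroxybenzylic bromide by the solvent should give the benzylic methyl ether, while the methyl ester cannot change in methanol.

Step 4
Reactants: 4 methyl 2,4-dihydroxy-3-(methoxymethyl)benzoate
Product: 5 methyl 2,4-bis(benzyloxy)-3-(methoxymethyl)benzoate
Conditions: BnBr (2.5 equiv), K2CO3, DMF, 60 °C
Reagents that add atoms: benzyl bromide, BrCc1ccccc1
Why: Williamson etherification in warm DMF alkylates the ester-chelated 2-OH as well as the 4-OH.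

Step 5
Reactants: 5 methyl 2,4-bis(benzyloxy)-3-(methoxymethyl)benzoate
Product: 6 methyl 2,4-bis(benzyloxy)-5-bromo-3-(methoxymethyl)benzoate
Conditions: NBS, MeCN, 0 °C → rt, dark
Reagents that add atoms: N-bromosuccinimide, O=C1CCC(=O)N1Br
Why: Electrophilic aromatic bromination should go to C5, which is ortho to one benzyloxy group and para to the other, and not to C6, which is meta to both and ortho to the ester.

Step 6
Reactants: 6 methyl 2,4-bis(benzyloxy)-5-bromo-3-(methoxymethyl)benzoate
Product: 8 methyl 2,4-bis(benzyloxy)-5-hydroxy-3-(methoxymethyl)benzoate, via pinacol boronate 7 (not isolated)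
Conditions: B2pin2, PdCl2(dppf) (cat.) [dppf = 1,1′-bis(diphenylphosphino)ferrocene], KOAc, 1,4-dioxane, 90 °C; then 30% H2O2, aq. Na2CO3, THF, 0 °C → rt
Reagents that add atoms: bis(pinacolato)diboron, CC1(C)OB(OC1(C)C)B1OC(C)(C)C(C)(C)O1 (boron of 7); hydrogen peroxide, OO (oxygen of 8)
Why: Miyaura borylation of the aryl bromide followed by oxidation of the C–B bond is a dependable bromide-to-phenol exchange that tolerates the ester and the benzyl ethers.

Step 7
Reactants: 8 methyl 2,4-bis(benzyloxy)-5-hydroxy-3-(methoxymethyl)benzoate
Product: 9 methyl 5-(allyloxy)-2,4-bis(benzyloxy)-3-(methoxymethyl)benzoate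
Conditions: allyl bromide, K2CO3, acetone, reflux
Reagents that add atoms: allyl bromide, C=CCBr
Why: Williamson etherification of the only free phenol.

Step 8
Reactants: 9 methyl 5-(allyloxy)-2,4-bis(benzyloxy)-3-(methoxymethyl)benzoate
Product: 10 methyl 2-allyl-4,6-bis(benzyloxy)-3-hydroxy-5-(methoxymethyl)benzoate
Conditions: N,N-diethylaniline, 190 °C
Reagents that add atoms: none
Why: The aromatic Claisen rearrangement ([3,3]-sigmatropic shift, then tautomerization) can deliver the allyl group only to the one unsubstituted ortho carbon, the one next to the ester, and at the same time frees the phenol needed for the ether bond to ring A.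

Step 9
Reactants: 11 cyclohexane-1,3-dione
Product: 12 2-allylcyclohexane-1,3-dione
Conditions: allyl bromide, KOH, H2O, Cu powder (cat.), rt
Reagents that add atoms: allyl bromide, C=CCBr
Why: C-Alkylation of the 1,3-dione enolate with an allylic halide in water is a long-used procedure that favours carbon over oxygen alkylation.

Step 10
Reactants: 12 2-allylcyclohexane-1,3-dione
Product: 13 2-allyl-3-chlorocyclohex-2-en-1-one
Conditions: (COCl)2, DMF (cat.), CH2Cl2, 0 °C → rt
Reagents that add atoms: oxalyl chloride, O=C(Cl)C(=O)Cl
Why: Vilsmeier-type conversion of the enolized 1,3-dione into the β-chloroenone is standard for 2-alkylcyclohexane-1,3-diones.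

Step 11
Reactants: 10 methyl 2-allyl-4,6-bis(benzyloxy)-3-hydroxy-5-(methoxymethyl)benzoate; 13 2-allyl-3-chlorocyclohex-2-en-1-one
Product: 14 methyl 2-allyl-3-[(2-allyl-3-oxocyclohex-1-en-1-yl)oxy]-4,6-bis(benzyloxy)-5-(methoxymethyl)benzoate
Conditions: Cs2CO3, DMF, 70 °C
Reagents that add atoms: none
Why: Addition–elimination (vinylogous acyl substitution) of the caesium phenoxide at the β-carbon of the chloroenone gives the vinylogous aryl ester, so the future diaryl ether oxygen is set without coupling two hindered arenes.

Step 12
Reactants: 14 methyl 2-allyl-3-[(2-allyl-3-oxocyclohex-1-en-1-yl)oxy]-4,6-bis(benzyloxy)-5-(methoxymethyl)benzoate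
Product: 15 methyl 2-allyl-3-{[2-allyl-3-(tert-butyldimethylsilyloxy)cyclohexa-1,3-dien-1-yl]oxy}-4,6-bis(benzyloxy)-5-(methoxymethyl)benzoate
Conditions: LiN(iPr)2 (LDA), THF, −78 °C; TBSOTf, −78 °C; Et3N quench
Reagents that add atoms: tert-butyldimethylsilyl trifluoromethanesulfonate, CC(C)(C)[Si](C)(C)OS(=O)(=O)C(F)(F)F
Why: Kinetic deprotonation of a vinylogous ester occurs at the α′-CH2, and O-silylation of the cross-conjugated enolate gives the 1-aryloxy-3-silyloxy-1,3-diene, while the hindered methyl benzoate and the benzylic ethers are not touched at −78 °C.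

Step 13
Reactants: 16 but-2-ynoic acid
Product: 17 benzyl but-2-ynoate
Conditions: BnBr, K2CO3, DMF, rt
Reagents that add atoms: benzyl bromide, BrCc1ccccc1
Why: Carboxylate O-alkylation gives the benzyl ester, chosen so that the ring A ester can later be removed by hydrogenolysis together with the benzyl ethers.

Step 14
Reactants: 15 methyl 2-allyl-3-{[2-allyl-3-(tert-butyldimethylsilyloxy)cyclohexa-1,3-dien-1-yl]oxy}-4,6-bis(benzyloxy)-5-(methoxymethyl)benzoate; 17 benzyl but-2-ynoate
Product: 19 benzyl 3-allyl-2-[2-allyl-4,6-bis(benzyloxy)-3-(methoxycarbonyl)-5-(methoxymethyl)phenoxy]-4-(tert-butyldimethylsilyloxy)-6-methylbenzoate, via bicyclo[2.2.2]octadiene adduct 18 (not isolated)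
Conditions: 17 (5 equiv), mesitylene, BHT (cat.), 175 °C, sealed tube
Reagents that add atoms: none
Why: The electron-rich cross-conjugated silyloxy diene of 15 adds across the triple bond of 17 in a thermal normal-demand [4+2] cycloaddition that forms the two ring A C–C bonds (silyl enol ether terminus to the methyl-bearing alkyne carbon, aryloxy-bearing terminus to the ester-bearing carbon), and the bicyclo[2.2.2]octa-2,5-diene 18 then loses its saturated two-carbon bridge as ethylene by retro-Diels–Alder reaction to give the benzene ring. This is the Alder–Rickert reaction, known for 1-alkoxy-3-silyloxycyclohexa-1,3-dienes (2-alkyl dienes included) with acetylenic esters. Ring A is closed by intermolecular cycloaddition, both bonds forming suprafacially in one step, and is made aromatic by the cycloreversion. No stereocentre remains, because the two bridgeheads of 18 become sp2 carbons. The step needs regioselectivity and a single extrusion path: the first follows from the matched polarization of the diene (both oxygen donors raise the coefficient at the unsubstituted terminus) and of the ynoate (largest LUMO coefficient at the β-carbon), the second from the fact that only the CH2–CH2 bridge can leave as a stable alkene, while the aryloxy group sits on a bridgehead and cannot be eliminated as phenoxide. The C-allyl groups, benzyl ethers and esters should be inert at this temperature, and the excess of ynoate should outrun any intramolecular reaction of the diene with the ring B allyl group.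

Step 15
Reactants: 19 benzyl 3-allyl-2-[2-allyl-4,6-bis(benzyloxy)-3-(methoxycarbonyl)-5-(methoxymethyl)phenoxy]-4-(tert-butyldimethylsilyloxy)-6-methylbenzoate
Product: 20 benzyl 2-{4,6-bis(benzyloxy)-3-(methoxycarbonyl)-5-(methoxymethyl)-2-[(E)-prop-1-enyl]phenoxy}-4-(tert-butyldimethylsilyloxy)-6-methyl-3-[(E)-prop-1-enyl]benzoate
Conditions: [RuClH(CO)(PPh3)3] (cat.), toluene, 90 °C
Reagents that add atoms: none
Why: Ruthenium hydride-catalysed alkene isomerization (hydrometalation/β-hydride elimination) moves both terminal double bonds next to the arenes; the alkene geometry, expected to be mainly (E), is of no consequence because both alkenes are cleaved in the next step.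

Step 16
Reactants: 20 the bis(propenyl) diaryl ether
Product: 21 benzyl 2-[4,6-bis(benzyloxy)-2-formyl-3-(methoxycarbonyl)-5-(methoxymethyl)phenoxy]-4-(tert-butyldimethylsilyloxy)-3-formyl-6-methylbenzoate
Conditions: OsO4 (cat.), NaIO4, 2,6-lutidine, 1,4-dioxane–H2O, rt
Reagents that add atoms: osmium tetroxide, O=[Os](=O)(=O)=O (catalytic, transfers the oxygen atoms and is regenerated by sodium periodate, [Na+].[O-]I(=O)(=O)=O)
Why: Lemieux–Johnson oxidative cleavage of both styrene-type alkenes gives the two aryl aldehydes without touching the benzyl groups or the electron-rich rings, which ozone might attack.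

Step 17
Reactants: 21 the dialdehyde
Product: 22 benzyl 2-{[5,7-bis(benzyloxy)-3-methoxy-6-(methoxymethyl)-1-oxo-1,3-dihydro-2-benzofuran-4-yl]oxy}-3-formyl-4-hydroxy-6-methylbenzoate (racemic at the acetal carbon)
Conditions: K2CO3, MeOH–THF, 0 °C → rt; aq. citric acid work-up
Reagents that add atoms: methanol, CO
Why: Methoxide adds to the ring B formyl group and the hemiacetal alkoxide closes on the neighbouring methyl ester (5-exo-trig, the normal-to-pseudo ester isomerization of 2-formylbenzoates), while the aryl silyl ether ortho to the other formyl group is cleaved by methanolysis; the new acetal centre forms as a racemate, which does not matter because this carbon is equilibrated in the last step.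

Step 18
Reactants: 22 the benzyl-protected pseudo-ester
Product: 23 2-{[5,7-dihydroxy-3-methoxy-6-(methoxymethyl)-1-oxo-1,3-dihydro-2-benzofuran-4-yl]oxy}-3-formyl-4-hydroxy-6-methylbenzoic acid (racemic)
Conditions: H2 (1 atm), 10% Pd/C, EtOAc, rt, stopped when debenzylation is complete
Reagents that add atoms: none
Why: Hydrogenolysis removes the benzyl ester and both aryl benzyl ethers, and the hydrogen-bonded, doubly ortho-substituted salicylaldehyde should survive, as formyl groups do in debenzylations of lichen depsides.

Step 19
Reactants: 23 the hydroxy acid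
Product: 24 depsidone in which the lactol OH and the CH2OH of salazinic acid are both methyl ethers (racemic)
Conditions: EDC·HCl, DMAP (cat.), CH2Cl2 (high dilution), 0 °C → rt
Reagents that add atoms: none
Why: Carbodiimide (Steglich-type) lactonization closes the seven-membered dibenzodioxepinone ring (7-exo-trig) through the only phenol within reach of the acid, the one ortho to the diaryl ether oxygen, since the other two phenols are para to the linking atoms and hydrogen-bonded to carbonyl groups.

Step 20
Reactants: 24 the bis(methyl ether) depsidone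
Product: 26 racemic salazinic acid, via dichloride 25 (not isolated)
Conditions: BCl3, CH2Cl2, −78 → 0 °C; then THF–H2O, rt
Reagents that add atoms: boron trichloride, ClB(Cl)Cl (chlorine of 25); water, O (oxygen of the two new OH groups)
Why: Lewis acid cleavage of the acetal methoxy group and of the ortho-hydroxybenzylic methyl ether should give the two activated chlorides, which water converts into the lactol and the benzyl alcohol, while the aryl ester and the aldehyde are inert to BCl3 in the cold; the lactol carbon is obtained as a racemate.

Step 21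
Reactants: 26 racemic salazinic acid (seeded with crystals of 27)
Product: 27 (S)-salazinic acid, the target
Conditions: slurry in MeCN–H2O, AcOH/NaOAc (cat.), glass beads, vigorous stirring, 25 °C; filtration, cold wash, drying
Reagents that add atoms: none
Why: Proposed new method: the lactol epimerizes in solution by opening to the achiral 2-formylbenzoic acid tautomer while the crystals do not, so grinding a seeded slurry should let the (S)-crystals grow at the expense of the (R)-crystals until the whole solid is one enantiomer, the configuration being set by the (S)-seeds; the closest known reaction type is attrition-enhanced deracemization (Viedma ripening) of conglomerates whose stereocentre racemizes in solution.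

**Compound list**

1 | methyl 2,4-dihydroxy-3-methylbenzoate | COC(=O)c1ccc(O)c(C)c1O | starting material
2 | methyl 2,4-diacetoxy-3-methylbenzoate | COC(=O)c1ccc(OC(C)=O)c(C)c1OC(C)=O | intermediate
3 | methyl 2,4-diacetoxy-3-(bromomethyl)benzoate | COC(=O)c1ccc(OC(C)=O)c(CBr)c1OC(C)=O | intermediate
4 | methyl 2,4-dihydroxy-3-(methoxymethyl)benzoate | COCc1c(O)ccc(C(=O)OC)c1O | intermediate
5 | methyl 2,4-bis(benzyloxy)-3-(methoxymethyl)benzoate | COCc1c(OCc2ccccc2)ccc(C(=O)OC)c1OCc1ccccc1 | intermediate
6 | methyl 2,4-bis(benzyloxy)-5-bromo-3-(methoxymethyl)benzoate | COCc1c(OCc2ccccc2)c(Br)cc(C(=O)OC)c1OCc1ccccc1 | intermediate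
7 | methyl 2,4-bis(benzyloxy)-3-(methoxymethyl)-5-(4,4,5,5-tetramethyl-1,3,2-dioxaborolan-2-yl)benzoate (not isolated) | COCc1c(OCc2ccccc2)c(B2OC(C)(C)C(C)(C)O2)cc(C(=O)OC)c1OCc1ccccc1 | intermediate
8 | methyl 2,4-bis(benzyloxy)-5-hydroxy-3-(methoxymethyl)benzoate | COCc1c(OCc2ccccc2)c(O)cc(C(=O)OC)c1OCc1ccccc1 | intermediate
9 | methyl 5-(allyloxy)-2,4-bis(benzyloxy)-3-(methoxymethyl)benzoate | C=CCOc1cc(C(=O)OC)c(OCc2ccccc2)c(COC)c1OCc1ccccc1 | intermediate
10 | methyl 2-allyl-4,6-bis(benzyloxy)-3-hydroxy-5-(methoxymethyl)benzoate (ring B phenol) | C=CCc1c(O)c(OCc2ccccc2)c(COC)c(OCc2ccccc2)c1C(=O)OC | intermediate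
11 | cyclohexane-1,3-dione | O=C1CCCC(=O)C1 | starting material
12 | 2-allylcyclohexane-1,3-dione | C=CCC1C(=O)CCCC1=O | intermediate
13 | 2-allyl-3-chlorocyclohex-2-en-1-one | C=CCC1=C(Cl)CCCC1=O | intermediate
14 | methyl 2-allyl-3-[(2-allyl-3-oxocyclohex-1-en-1-yl)oxy]-4,6-bis(benzyloxy)-5-(methoxymethyl)benzoate | C=CCC1=C(Oc2c(CC=C)c(C(=O)OC)c(OCc3ccccc3)c(COC)c2OCc2ccccc2)CCCC1=O | intermediate
15 | methyl 2-allyl-3-{[2-allyl-3-(tert-butyldimethylsilyloxy)cyclohexa-1,3-dien-1-yl]oxy}-4,6-bis(benzyloxy)-5-(methoxymethyl)benzoate | C=CCC1=C(Oc2c(CC=C)c(C(=O)OC)c(OCc3ccccc3)c(COC)c2OCc2ccccc2)CCC=C1O[Si](C)(C)C(C)(C)C | intermediate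
16 | but-2-ynoic acid | CC#CC(=O)O | starting material
17 | benzyl but-2-ynoate | CC#CC(=O)OCc1ccccc1 | intermediate
18 | bicyclo[2.2.2]octa-2,5-diene adduct: C1 (bridgehead) carries the ring B aryloxy group, C2 the benzyl ester, C3 the methyl, C5 the silyloxy group, C6 the allyl group (racemic, not isolated) | CC1=C(C(=O)OCc2ccccc2)C2(Oc3c(CC=C)c(C(=O)OC)c(OCc4ccccc4)c(COC)c3OCc3ccccc3)CCC1C(O[Si](C)(C)C(C)(C)C)=C2CC=C | intermediate
19 | benzyl 3-allyl-2-[2-allyl-4,6-bis(benzyloxy)-3-(methoxycarbonyl)-5-(methoxymethyl)phenoxy]-4-(tert-butyldimethylsilyloxy)-6-methylbenzoate | Cc1cc(O[Si](C)(C)C(C)(C)C)c(CC=C)c(Oc2c(CC=C)c(C(=O)OC)c(OCc3ccccc3)c(COC)c2OCc2ccccc2)c1C(=O)OCc1ccccc1 | intermediate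
20 | benzyl 2-{4,6-bis(benzyloxy)-3-(methoxycarbonyl)-5-(methoxymethyl)-2-[(E)-prop-1-enyl]phenoxy}-4-(tert-butyldimethylsilyloxy)-6-methyl-3-[(E)-prop-1-enyl]benzoate | Cc1cc(O[Si](C)(C)C(C)(C)C)c(/C=C/C)c(Oc2c(/C=C/C)c(C(=O)OC)c(OCc3ccccc3)c(COC)c2OCc2ccccc2)c1C(=O)OCc1ccccc1 | intermediate
21 | benzyl 2-[4,6-bis(benzyloxy)-2-formyl-3-(methoxycarbonyl)-5-(methoxymethyl)phenoxy]-4-(tert-butyldimethylsilyloxy)-3-formyl-6-methylbenzoate | Cc1cc(O[Si](C)(C)C(C)(C)C)c(C=O)c(Oc2c(C=O)c(C(=O)OC)c(OCc3ccccc3)c(COC)c2OCc2ccccc2)c1C(=O)OCc1ccccc1 | intermediate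
22 | benzyl 2-{[5,7-bis(benzyloxy)-3-methoxy-6-(methoxymethyl)-1-oxo-1,3-dihydro-2-benzofuran-4-yl]oxy}-3-formyl-4-hydroxy-6-methylbenzoate (racemic) | Cc1cc(O)c(C=O)c(Oc2c3C(OC)OC(=O)c3c(OCc3ccccc3)c(COC)c2OCc2ccccc2)c1C(=O)OCc1ccccc1 | intermediate
23 | 2-{[5,7-dihydroxy-3-methoxy-6-(methoxymethyl)-1-oxo-1,3-dihydro-2-benzofuran-4-yl]oxy}-3-formyl-4-hydroxy-6-methylbenzoic acid (racemic) | Cc1cc(O)c(C=O)c(Oc2c3C(OC)OC(=O)c3c(O)c(COC)c2O)c1C(=O)O | intermediate
24 | depsidone: salazinic acid with the lactol OH and the CH2OH as methyl ethers (racemic) | Cc1cc(O)c(C=O)c2c1C(=O)Oc1c(COC)c(O)c3c(c1O2)C(OC)OC3=O | intermediate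
25 | dichloride: 24 with both methoxy groups replaced by chlorine (racemic; phenols boron-bound in the flask, not isolated) | Cc1cc(O)c(C=O)c2c1C(=O)Oc1c(CCl)c(O)c3c(c1O2)C(Cl)OC3=O | intermediate
26 | racemic salazinic acid | Cc1cc(O)c(C=O)c2c1C(=O)Oc1c(CO)c(O)c3c(c1O2)C(O)OC3=O | intermediate
27 | (S)-salazinic acid (CNP0166154.1) | Cc1cc(O)c(C=O)c2c1C(=O)Oc1c(CO)c(O)c3c(c1O2)[C@@H](O)OC3=O | target

**Step count and risks**

Total: 21 steps. Longest linear sequence: 18 steps (steps 1–8, 11, 12, 14–21).

Step 21 is the one step that goes beyond known chemistry. The racemate may crystallize as a racemic compound and not as a conglomerate, or epimerization in the slurry may be too slow, so that grinding cannot enrich one enantiomer. The fallback sets out from 26 and uses preparative chromatography on a polysaccharide chiral stationary phase with a cold aprotic eluent. The (S)-fraction is evaporated cold and comes back to the route as solid 27. The (R)-fraction is left in warm wet solvent with a trace of acid until it has returned to 26 and is recycled. This fallback makes no new compound (F0).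

In step 14 the cycloaddition may be too slow because the aryloxy-bearing diene terminus is shielded, which would give the diene time to isomerize or lose its silyl group and the ynoate time to oligomerize. The fallback sets out from 15 and replaces 17 by its more reactive allenic isomer, commercial benzyl buta-2,3-dienoate, at 80–100 °C. Addition across the ester-conjugated double bond, with the same regiochemistry, should give the exo-methylene bicyclo[2.2.2]octene adduct F1. DBU then moves the exocyclic double bond into conjugation with the ester to give 18, which on further heating loses ethylene and comes back to the route at 19.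

In step 11 the addition–elimination may stall because both partners are hindered (a phenoxide with two ortho substituents, a β-carbon next to the allyl-bearing α-carbon), so that the chloroenone is slowly hydrolysed back to the dione. The fallback sets out from 12 and 10. Dione 12 is converted with Tf2O and pyridine in CH2Cl2 at −78 °C into 2-allyl-3-oxocyclohex-1-en-1-yl trifluoromethanesulfonate F2. F2 is joined to phenol 10 by palladium-catalysed C–O coupling of a vinyl triflate with a phenol (Pd2(dba)3, 2-di-tert-butylphosphino-2′,4′,6′-triisopropylbiphenyl, K3PO4, toluene, 80 °C), in which bond formation by reductive elimination is less sensitive to crowding. It comes back to the route at 14.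

Further compounds
F0 | step 21 | none | none
F1 | step 14 | exo-methylene bicyclo[2.2.2]oct-5-ene adduct of 15 and benzyl buta-2,3-dienoate (racemic) | C=C1C(C(=O)OCc2ccccc2)C2(Oc3c(CC=C)c(C(=O)OC)c(OCc4ccccc4)c(COC)c3OCc3ccccc3)CCC1C(O[Si](C)(C)C(C)(C)C)=C2CC=C
F2 | step 11 | 2-allyl-3-oxocyclohex-1-en-1-yl trifluoromethanesulfonate | C=CCC1=C(OS(=O)(=O)C(F)(F)F)CCCC1=O
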